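## Retrosynthetic overview

1. The target is epiafzelechin-(4β→6)-epicatechin 3-O-gallate. The last step is one global hydrogenolysis of an undecabenzyl ether that also carries a temporary bromine on C8' of ring D.
2. Both C–C bonds at C4 of the upper unit are cut: C4–C4a (ring C) and C4–C6' (interflavan bond). This leaves an acyclic (2S,3R)-3-aryloxy-2-benzyloxypropanal (C4 = CHO, ring A attached through O1 to C2) and a 6-iodo-8-bromo epicatechin gallate.
3. Enabling feature: C4 is a diarylmethine between two phloroglucinol-type rings. O5' and O7' (ortho) and O1' (para) of ring D stabilise a cation at C4 as well as ring A would. The cation is therefore placed on ring D, and ring A, tied through O1–C2 and with two equivalent ortho carbons, is the nucleophile that closes ring C.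
4. C2 and C3 come from an Evans syn glycolate aldol. O1–C8a comes from a copper-catalysed O-arylation with retention. C2', C3' and rings D, E, F come from (−)-epicatechin.
5. Ring order: rings A, B, D, E, F and G are bought. Ring C is the only ring made, and it is made last, in the same flask as the interflavan bond.

Key step: step 13

Assumption: upper unit = rings A, B, C with unprimed atoms; lower unit = rings D, E, F with primed atoms; galloyl = ring G. Names of monomeric lower-unit compounds keep the usual unprimed flavan numbers. 5-Iodoresorcinol, 3,4,5-tris(benzyloxy)benzoic acid and (−)-epicatechin are taken as commercial.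

## Route

Step 1
Reactants: 1 (S)-4-benzyloxazolidin-2-one; 2 (benzyloxy)acetyl chloride
Product: 3 (S)-4-benzyl-3-[(benzyloxy)acetyl]oxazolidin-2-one
Conditions: Et3N, DMAP (cat.), CH2Cl2, 0 °C to rt
Reagents that add atoms: none
Why: DMAP-catalysed N-acylation of an oxazolidinone with an acid chloride is a standard loading of the Evans auxiliary and touches no stereocentre.

Step 2
Reactants: 3 (S)-4-benzyl-3-[(benzyloxy)acetyl]oxazolidin-2-one; 4 4-(benzyloxy)benzaldehyde
Product: 7 (S)-4-benzyl-3-{(2S,3R)-2-(benzyloxy)-3-[4-(benzyloxy)phenyl]-3-hydroxypropanoyl}oxazolidin-2-one, via dibutylboron Z-enolate 5 (not isolated), via dibutylboron aldolate 6 (not isolated)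
Conditions: Bu2BOTf, Et3N, CH2Cl2, −78 to 0 °C; 4, −78 to 0 °C; then H2O2, MeOH, pH 7 buffer, 0 °C
Reagents that add atoms: none
Why: Evans syn aldol reaction: the (Z)-boron enolate 5 adds through a closed Zimmerman–Traxler chair on the face away from the benzyl group of the auxiliary, which sets the carbinol carbon (later C2) and the benzyloxy carbon (later C3) together in the syn relationship that becomes 2,3-cis in ring C.

Step 3
Reactants: 7 Evans syn aldol adduct
Product: 8 (1R,2R)-2-(benzyloxy)-1-[4-(benzyloxy)phenyl]propane-1,3-diol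
Conditions: LiBH4, H2O (1 equiv), Et2O, 0 °C
Reagents that add atoms: none
Why: Reductive removal of the auxiliary with LiBH4 is standard for Evans aldol adducts, leaves both stereocentres alone and removes the β-hydroxy carbonyl unit that would undergo retro-aldol cleavage under the basic arylation of step 6.

Step 4
Reactants: 8 (1R,2R)-2-(benzyloxy)-1-[4-(benzyloxy)phenyl]propane-1,3-diol
Product: 9 (1R,2R)-2-(benzyloxy)-1-[4-(benzyloxy)phenyl]-3-[(tert-butyldiphenylsilyl)oxy]propan-1-ol
Conditions: TBDPSCl, imidazole, CH2Cl2, 0 °C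
Reagents that add atoms: tert-butyl(chloro)diphenylsilane, CC(C)(C)[Si](Cl)(c1ccccc1)c1ccccc1
Why: Selective silylation: the bulky silyl chloride takes the primary hydroxyl far faster than the hindered secondary benzylic one, and this silyl group is slow to migrate.

Step 5
Reactants: 10 5-iodobenzene-1,3-diol (5-iodoresorcinol)
Product: 11 1,3-bis(benzyloxy)-5-iodobenzene
Conditions: BnBr, K2CO3, DMF, rt
Reagents that add atoms: benzyl bromide, BrCc1ccccc1
Why: Williamson ether synthesis on two acidic phenols, under which the aryl iodide is inert.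

Step 6
Reactants: 9 mono-silylated diol; 11 1,3-bis(benzyloxy)-5-iodobenzene
Product: 12 tert-butyl{(2R,3R)-2-(benzyloxy)-3-[3,5-bis(benzyloxy)phenoxy]-3-[4-(benzyloxy)phenyl]propoxy}diphenylsilane
Conditions: CuI (10 mol %), 3,4,7,8-tetramethyl-1,10-phenanthroline (20 mol %), Cs2CO3, 4 Å MS, toluene, 110 °C
Reagents that add atoms: none
Why: Ullmann-type copper-catalysed C–O coupling of an aryl iodide with a secondary alcohol; the C–O bond of the alcohol is not broken, so the configuration at the later C2 is retained, and the two meta benzyloxy groups do not deactivate the iodide.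

Step 7
Reactants: 12 silyl-protected aryl ether
Product: 13 (2R,3R)-2-(benzyloxy)-3-[3,5-bis(benzyloxy)phenoxy]-3-[4-(benzyloxy)phenyl]propan-1-ol
Conditions: Bu4NF, AcOH, THF, rt
Reagents that add atoms: none
Why: Fluoride-driven cleavage of the Si–O bond, buffered with AcOH so that no free alkoxide builds up; benzyl and aryl ethers are untouched.

Step 8
Reactants: 13 primary alcohol
Product: 14 (2S,3R)-2-(benzyloxy)-3-[3,5-bis(benzyloxy)phenoxy]-3-[4-(benzyloxy)phenyl]propanal
Conditions: Dess–Martin periodinane, CH2Cl2, 0 °C to rt; used without chromatography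
Reagents that add atoms: none
Why: The Dess–Martin oxidation needs no base, so neither epimerisation at the α-benzyloxy carbon nor β-elimination of the aryloxide is expected.

Step 9
Reactants: 15 (−)-epicatechin
Product: 16 5,7,3',4'-tetra-O-benzyl-(−)-epicatechin
Conditions: BnBr, K2CO3, DMF, 0 °C to rt, Ar
Reagents that add atoms: benzyl bromide, BrCc1ccccc1
Why: Williamson ether synthesis in which K2CO3 deprotonates only the four phenols, so the C3' hydroxyl stays free and both chiral-pool stereocentres are kept.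

Step 10
Reactants: 16 5,7,3',4'-tetra-O-benzyl-(−)-epicatechin
Product: 17 8-bromo-5,7,3',4'-tetra-O-benzyl-(−)-epicatechin
Conditions: NBS, CH2Cl2, −45 °C to rt
Reagents that add atoms: N-bromosuccinimide, O=C1CCC(=O)N1Br
Why: Electrophilic aromatic bromination goes to C8', the most nucleophilic position of ring D in benzylated flavan-3-ols, and installs a temporary blocking atom that step 14 removes.

Step 11
Reactants: 17 8-bromo-5,7,3',4'-tetra-O-benzyl-(−)-epicatechin
Product: 18 8-bromo-6-iodo-5,7,3',4'-tetra-O-benzyl-(−)-epicatechin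
Conditions: NIS, CF3CO2H (cat.), CH2Cl2, 0 °C to rt, dark
Reagents that add atoms: N-iodosuccinimide, O=C1CCC(=O)N1I
Why: A second electrophilic aromatic halogenation can only take the one remaining activated position of ring D, C6' between the two benzyloxy groups, since ring E is much less activated.

Step 12
Reactants: 18 8-bromo-6-iodo-5,7,3',4'-tetra-O-benzyl-(−)-epicatechin; 19 3,4,5-tris(benzyloxy)benzoic acid
Product: 20 8-bromo-6-iodo-5,7,3',4'-tetra-O-benzyl-(−)-epicatechin 3-O-[3,4,5-tris(benzyloxy)benzoate]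
Conditions: DCC, DMAP (cat.), CH2Cl2, rt
Reagents that add atoms: none
Why: Steglich esterification of the secondary C3' hydroxyl, in which the C3'–O bond is not broken and the configuration is kept.

Step 13
Reactants: 20 6-iodo-8-bromo epicatechin gallate (perbenzylated); 14 (2S,3R)-aldehyde
Product: 24 3,5,7,4'-tetra-O-benzylepiafzelechin-(4β→6)-8-bromo-5,7,3',4'-tetra-O-benzylepicatechin 3-O-(3,4,5-tri-O-benzylgallate), via C6' arylmagnesium chloride 21 (not isolated), via C4 carbinol 22 (not isolated), via C4 benzylic cation 23 (not isolated)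
Conditions: iPrMgCl·LiCl, THF, −20 °C; 14, −40 to −10 °C; then CH2Cl2 (to 0.01 M), CF3CO2H, −40 to 0 °C
Reagents that add atoms: none
Why: Iodine–magnesium exchange at C6' (faster than at the C8' bromide and tolerated at −20 °C by the hindered, electron-rich gallate ester) gives 21, whose 1,2-addition to aldehyde 14 forms the interflavan bond C4–C6' regiospecifically and gives carbinol 22 as a mixture of C4 epimers that does not matter. Acidification ionises only this 2,4,6-trioxygenated benzylic alcohol to cation 23, stabilised by O5', O7' and O1' of ring D, and an ortho carbon of the 3,5-bis(benzyloxy)phenoxy ring held by O1 on C2 attacks C4, forms C4–C4a and rearomatises by loss of a proton. The closest known reaction types are halogen–magnesium exchange followed by carbonyl addition and the acid-induced intramolecular Friedel–Crafts cyclisation of 1-aryl-3-aryloxypropan-1-ols to 4-arylchromans, a relative of the capture of flavan C4 cations in proanthocyanidin synthesis. Ring C closes in the 6-exo-trig mode with respect to the C4=C6' bond of the quinone-methide-like cation, while the arene bond C4a=C8a ends up inside the new ring. The new stereocentre C4 is controlled by C3: allylic 1,3-strain with the two ortho benzyloxy groups of ring D puts H3 in the plane of the cation, so C2 with its tethered ring A lies on one face and O3 on the other, and bond formation anti to O3 gives the 3,4-trans (4β) product, which should also be the more stable epimer. The step needs intramolecular over intermolecular capture (six-membered transition state, high dilution), ionisation at C4 and not at the mono-oxygenated benzylic C2–O1 ether (weak acid, low temperature) and ortho attack on ring A, which is no issue because its two ortho positions are equivalent and the para position cannot reach C4.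

Step 14
Reactants: 24 protected, C8'-brominated dimer
Product: 25 epiafzelechin-(4β→6)-epicatechin 3-O-gallate (CNP0210310.1)
Conditions: H2 (1 atm), Pd(OH)2/C, Et3N (1.1 equiv), THF/MeOH/H2O, rt
Reagents that add atoms: none
Why: Catalytic hydrogenolysis should cleave the eleven benzyl ethers and the C8'–Br bond in one operation while Et3N binds the HBr, and the gallate ester, the interflavan bond and the five stereocentres are not affected.

## Compound list

1 | (S)-4-benzyloxazolidin-2-one | O=C1N[C@@H](Cc2ccccc2)CO1 | starting material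
2 | (benzyloxy)acetyl chloride | O=C(Cl)COCc1ccccc1 | starting material
3 | (S)-4-benzyl-3-[(benzyloxy)acetyl]oxazolidin-2-one | O=C(COCc1ccccc1)N1[C@@H](Cc2ccccc2)COC1=O | intermediate
4 | 4-(benzyloxy)benzaldehyde | O=Cc1ccc(OCc2ccccc2)cc1 | starting material
5 | dibutylboron (Z)-enolate of 3 | CCCCB(CCCC)O/C(=C\OCc1ccccc1)N1[C@@H](Cc2ccccc2)COC1=O | intermediate
6 | dibutylboron aldolate of 7 | CCCCB(CCCC)O[C@H](c1ccc(OCc2ccccc2)cc1)[C@@H](C(=O)N1[C@@H](Cc2ccccc2)COC1=O)OCc1ccccc1 | intermediate
7 | (S)-4-benzyl-3-{(2S,3R)-2-(benzyloxy)-3-[4-(benzyloxy)phenyl]-3-hydroxypropanoyl}oxazolidin-2-one | O[C@H](c1ccc(OCc2ccccc2)cc1)[C@@H](C(=O)N1[C@@H](Cc2ccccc2)COC1=O)OCc1ccccc1 | intermediate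
8 | (1R,2R)-2-(benzyloxy)-1-[4-(benzyloxy)phenyl]propane-1,3-diol | O[C@H](c1ccc(OCc2ccccc2)cc1)[C@@H](CO)OCc1ccccc1 | intermediate
9 | (1R,2R)-2-(benzyloxy)-1-[4-(benzyloxy)phenyl]-3-[(tert-butyldiphenylsilyl)oxy]propan-1-ol | O[C@H](c1ccc(OCc2ccccc2)cc1)[C@@H](CO[Si](c1ccccc1)(c1ccccc1)C(C)(C)C)OCc1ccccc1 | intermediate
10 | 5-iodobenzene-1,3-diol | Oc1cc(O)cc(I)c1 | starting material
11 | 1,3-bis(benzyloxy)-5-iodobenzene | Ic1cc(OCc2ccccc2)cc(OCc2ccccc2)c1 | intermediate
12 | tert-butyl{(2R,3R)-2-(benzyloxy)-3-[3,5-bis(benzyloxy)phenoxy]-3-[4-(benzyloxy)phenyl]propoxy}diphenylsilane | C(c1ccccc1)Oc1cc(OCc2ccccc2)cc(O[C@H](c2ccc(OCc3ccccc3)cc2)[C@@H](CO[Si](c2ccccc2)(c2ccccc2)C(C)(C)C)OCc2ccccc2)c1 | intermediate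
13 | (2R,3R)-2-(benzyloxy)-3-[3,5-bis(benzyloxy)phenoxy]-3-[4-(benzyloxy)phenyl]propan-1-ol | C(c1ccccc1)Oc1cc(OCc2ccccc2)cc(O[C@H](c2ccc(OCc3ccccc3)cc2)[C@@H](CO)OCc2ccccc2)c1 | intermediate
14 | (2S,3R)-2-(benzyloxy)-3-[3,5-bis(benzyloxy)phenoxy]-3-[4-(benzyloxy)phenyl]propanal | C(c1ccccc1)Oc1cc(OCc2ccccc2)cc(O[C@H](c2ccc(OCc3ccccc3)cc2)[C@@H](C=O)OCc2ccccc2)c1 | intermediate
15 | (−)-epicatechin, (2R,3R) | O[C@@H]1Cc2c(O)cc(O)cc2O[C@@H]1c1ccc(O)c(O)c1 | starting material
16 | 5,7,3',4'-tetra-O-benzyl-(−)-epicatechin | O[C@@H]1Cc2c(OCc3ccccc3)cc(OCc3ccccc3)cc2O[C@@H]1c1ccc(OCc2ccccc2)c(OCc2ccccc2)c1 | intermediate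
17 | 8-bromo-5,7,3',4'-tetra-O-benzyl-(−)-epicatechin | O[C@@H]1Cc2c(OCc3ccccc3)cc(OCc3ccccc3)c(Br)c2O[C@@H]1c1ccc(OCc2ccccc2)c(OCc2ccccc2)c1 | intermediate
18 | 8-bromo-6-iodo-5,7,3',4'-tetra-O-benzyl-(−)-epicatechin | O[C@@H]1Cc2c(OCc3ccccc3)c(I)c(OCc3ccccc3)c(Br)c2O[C@@H]1c1ccc(OCc2ccccc2)c(OCc2ccccc2)c1 | intermediate
19 | 3,4,5-tris(benzyloxy)benzoic acid | OC(=O)c1cc(OCc2ccccc2)c(OCc2ccccc2)c(OCc2ccccc2)c1 | starting material
20 | 8-bromo-6-iodo-5,7,3',4'-tetra-O-benzyl-(−)-epicatechin 3-O-[3,4,5-tris(benzyloxy)benzoate] | O=C(O[C@@H]1Cc2c(OCc3ccccc3)c(I)c(OCc3ccccc3)c(Br)c2O[C@@H]1c1ccc(OCc2ccccc2)c(OCc2ccccc2)c1)c1cc(OCc2ccccc2)c(OCc2ccccc2)c(OCc2ccccc2)c1 | intermediate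
21 | C6' arylmagnesium chloride (20 with MgCl in place of iodine) | O=C(O[C@@H]1Cc2c(OCc3ccccc3)c([Mg]Cl)c(OCc3ccccc3)c(Br)c2O[C@@H]1c1ccc(OCc2ccccc2)c(OCc2ccccc2)c1)c1cc(OCc2ccccc2)c(OCc2ccccc2)c(OCc2ccccc2)c1 | intermediate
22 | C4 carbinol (adduct of 21 and 14, both C4 epimers, first formed as its magnesium alkoxide) | O=C(O[C@@H]1Cc2c(OCc3ccccc3)c(C(O)[C@@H](OCc3ccccc3)[C@H](Oc3cc(OCc4ccccc4)cc(OCc4ccccc4)c3)c3ccc(OCc4ccccc4)cc3)c(OCc3ccccc3)c(Br)c2O[C@@H]1c1ccc(OCc2ccccc2)c(OCc2ccccc2)c1)c1cc(OCc2ccccc2)c(OCc2ccccc2)c(OCc2ccccc2)c1 | intermediate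
23 | C4 benzylic cation stabilised by ring D | O=C(O[C@@H]1Cc2c(OCc3ccccc3)c([CH+][C@@H](OCc3ccccc3)[C@H](Oc3cc(OCc4ccccc4)cc(OCc4ccccc4)c3)c3ccc(OCc4ccccc4)cc3)c(OCc3ccccc3)c(Br)c2O[C@@H]1c1ccc(OCc2ccccc2)c(OCc2ccccc2)c1)c1cc(OCc2ccccc2)c(OCc2ccccc2)c(OCc2ccccc2)c1 | intermediate
24 | 3,5,7,4'-tetra-O-benzylepiafzelechin-(4β→6)-8-bromo-5,7,3',4'-tetra-O-benzylepicatechin 3-O-(3,4,5-tri-O-benzylgallate); upper unit 2,3-cis-3,4-trans | O=C(O[C@@H]1Cc2c(OCc3ccccc3)c([C@H]3c4c(OCc5ccccc5)cc(OCc5ccccc5)cc4O[C@H](c4ccc(OCc5ccccc5)cc4)[C@@H]3OCc3ccccc3)c(OCc3ccccc3)c(Br)c2O[C@@H]1c1ccc(OCc2ccccc2)c(OCc2ccccc2)c1)c1cc(OCc2ccccc2)c(OCc2ccccc2)c(OCc2ccccc2)c1 | intermediate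
25 | epiafzelechin-(4β→6)-epicatechin 3-O-gallate; upper unit (2R,3R,4S), lower unit (2R,3R) | O=C(O[C@@H]1Cc2c(cc(O)c([C@H]3c4c(O)cc(O)cc4O[C@H](c4ccc(O)cc4)[C@@H]3O)c2O)O[C@@H]1c1ccc(O)c(O)c1)c1cc(O)c(O)c(O)c1 | target

## Step count and risks

Total step count: 14. Longest linear sequence: 9 steps (1, 2, 3, 4, 6, 7, 8, 13, 14).

**Step 13.**
- What may go wrong: the organomagnesium species may attack the gallate ester, the aldehyde may be enolised or lose its β-aryloxide instead of being added to, or the cation may be captured intermolecularly.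
- Fallback: it sets out from 14 and 17 (with 19), returns at 24, and reverses the order of the two bond formations at C4.
- Aldehyde 14 is first cyclised alone (BF3·OEt2, CH2Cl2, −78 °C, intramolecular Friedel–Crafts hydroxyalkylation). This gives the 3,5,7,4'-tetra-O-benzyl flavan-3,4-diol of the epiafzelechin series F1.
- Bromide 17 is esterified with 19 (DCC, DMAP) to the iodine-free 8-bromo gallate F2.
- F1 is then ionised with TMSOTf (cat., CH2Cl2, −78 °C) in the presence of an excess of F2. The C8' bromine leaves only C6' open, and attack anti to O3 should give 24.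

**Step 6.**
- What may go wrong: transfer of the hindered secondary benzylic alkoxide to copper may be slow, the silyl group may migrate to that alkoxide, or the alcohol may be oxidised.
- Fallback: it sets out from 9, returns at 12, and forms the ether at the sp3 carbon with inversion instead of at the arene.
- Dess–Martin oxidation of 9 gives the α-benzyloxy aryl ketone F3.
- Chelation-controlled reduction with Zn(BH4)2 (Et2O, −30 °C) should give the anti (1S,2R) alcohol F4.
- A Mitsunobu reaction of F4 with commercial 3,5-bis(benzyloxy)phenol (PPh3, DIAD, toluene, 0 °C) inverts the carbinol carbon and gives 12.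

**Step 14.**
- What may go wrong: cleavage of the hindered benzyl ethers around the interflavan bond may be incomplete, or HBr may cleave that bond once the phenols are free.
- Fallback: it sets out from 24, returns at 25, and separates the two events.
- A radical chain debromination (Bu3SnH, AIBN, toluene, 80 °C) gives the bromine-free undecabenzyl dimer F5.
- F5 is then hydrogenolysed under neutral conditions (H2, Pd(OH)2/C, THF/MeOH/H2O) to 25, with no acid formed.

## Further compounds

F1 | step 13 | (2R,3R)-3,5,7-tris(benzyloxy)-2-[4-(benzyloxy)phenyl]chroman-4-ol (C4 epimers) | OC1c2c(OCc3ccccc3)cc(OCc3ccccc3)cc2O[C@H](c2ccc(OCc3ccccc3)cc2)[C@@H]1OCc1ccccc1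
F2 | step 13 | 8-bromo-5,7,3',4'-tetra-O-benzyl-(−)-epicatechin 3-O-[3,4,5-tris(benzyloxy)benzoate] | O=C(O[C@@H]1Cc2c(OCc3ccccc3)cc(OCc3ccccc3)c(Br)c2O[C@@H]1c1ccc(OCc2ccccc2)c(OCc2ccccc2)c1)c1cc(OCc2ccccc2)c(OCc2ccccc2)c(OCc2ccccc2)c1
F3 | step 6 | (R)-2-(benzyloxy)-1-[4-(benzyloxy)phenyl]-3-[(tert-butyldiphenylsilyl)oxy]propan-1-one | O=C(c1ccc(OCc2ccccc2)cc1)[C@@H](CO[Si](c1ccccc1)(c1ccccc1)C(C)(C)C)OCc1ccccc1
F4 | step 6 | (1S,2R)-2-(benzyloxy)-1-[4-(benzyloxy)phenyl]-3-[(tert-butyldiphenylsilyl)oxy]propan-1-ol | O[C@@H](c1ccc(OCc2ccccc2)cc1)[C@@H](CO[Si](c1ccccc1)(c1ccccc1)C(C)(C)C)OCc1ccccc1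
F5 | step 14 | 3,5,7,4'-tetra-O-benzylepiafzelechin-(4β→6)-5,7,3',4'-tetra-O-benzylepicatechin 3-O-(3,4,5-tri-O-benzylgallate) | O=C(O[C@@H]1Cc2c(OCc3ccccc3)c([C@H]3c4c(OCc5ccccc5)cc(OCc5ccccc5)cc4O[C@H](c4ccc(OCc5ccccc5)cc4)[C@@H]3OCc3ccccc3)c(OCc3ccccc3)cc2O[C@@H]1c1ccc(OCc2ccccc2)c(OCc2ccccc2)c1)c1cc(OCc2ccccc2)c(OCc2ccccc2)c(OCc2ccccc2)c1
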